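**Retrosynthetic overview**

1. The strategy rests on ring B (C5–C6–C7–C8–C9–C10): it joins the quaternary C10 of ring A to a ring C that is the hydroquinone (C11–OH, C14–OH, C12–OMe, C13–isopropyl) of 2-methoxy-3-isopropyl-1,4-benzoquinone, so C7–C8 and C9–C10 are the two bonds of a quinone [4+2] adduct.
2. Late stage: target ⇐ deacetylation ⇐ benzylic oxidation at C7 ⇐ δ-lactone C19(=O)–O–C20 from the 1,3-diaxial 4β-CO2Me/10β-CH2OH pair ⇐ α-face hydrogenation of C5=C6 ⇐ hydroquinone 15.
3. Key disconnection: 15 ⇐ ring A diene 9 (C7=C6–C5=C10, CH2OTBS on C10, C4 stereocenter in place) + quinone 13 (unsubstituted C8=C9), followed by enolisation of the adduct.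
4. Diene 9 ⇐ methyl 2-oxocyclohexanecarboxylate (auxiliary-controlled C4 methylation, bromoformylation, vinyl coupling, reduction, silylation); quinone 13 ⇐ 1,2,4-trimethoxybenzene (ortho-lithiation/acetone, ionic hydrogenation, oxidative demethylation).
5. Ring order: rings A and C are brought in preformed, ring B is closed in step 10, the lactone ring in step 13.

Key step: step 10

Assumption: the lithio enamine of the D-valine tert-butyl ester auxiliary is taken to deliver the (S)-keto ester 5 under the toluene/HMPA protocol; should the sense be opposite, steps 1 and 2 are run unchanged with L-valine tert-butyl ester.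

**Route**

Step 1
Reactants: 1 methyl 2-oxocyclohexane-1-carboxylate; 2 D-valine tert-butyl ester
Product: 3 methyl 2-{[(2R)-1-tert-butoxy-3-methyl-1-oxobutan-2-yl]amino}cyclohex-1-ene-1-carboxylate
Conditions: AcOH (cat.), 4 Å molecular sieves, toluene, 60 °C
Reagents that add atoms: none
Why: Condensation of a β-keto ester with a primary amine gives the hydrogen-bonded, conjugated enamino ester once water is removed, and no stereocenter is formed.

Step 2
Reactants: 3 methyl 2-{[(2R)-1-tert-butoxy-3-methyl-1-oxobutan-2-yl]amino}cyclohex-1-ene-1-carboxylate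
Product: 5 methyl (S)-1-methyl-2-oxocyclohexane-1-carboxylate, via alkylated imine 4 (not isolated)
Conditions: LiN(iPr)2, toluene, −78 °C; HMPA (1 equiv); MeI, −78 → −40 °C; then aq. citric acid, THF, rt
Reagents that add atoms: iodomethane (CI); water (O)
Why: Auxiliary-controlled alkylation of a chelated lithio enamine (aza-enolate) should set the quaternary C4 center because the valine isopropyl group screens one face of the planar anion, and mild acid hydrolysis of imine 4 releases ketone 5 and the recoverable amino ester.

Step 3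
Reactants: 5 methyl (S)-1-methyl-2-oxocyclohexane-1-carboxylate
Product: 6 methyl (R)-2-bromo-3-formyl-1-methylcyclohex-2-ene-1-carboxylate
Conditions: PBr3, DMF, CHCl3, 0 → 60 °C; then ice-water
Reagents that add atoms: phosphorus tribromide (BrP(Br)Br); N,N-dimethylformamide (CN(C)C=O); water (O)
Why: Vilsmeier–Haack–Arnold bromoformylation should work because the ketone can enolise only toward C10, where the enol is formylated while the carbonyl oxygen at C5 is exchanged for bromide; the quaternary center is untouched and the descriptor becomes R only because bromine raises the CIP rank of C5.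

Step 4
Reactants: 6 methyl (R)-2-bromo-3-formyl-1-methylcyclohex-2-ene-1-carboxylate
Product: 7 methyl (S)-3-formyl-1-methyl-2-vinylcyclohex-2-ene-1-carboxylate
Conditions: vinylboronic acid pinacol ester, Pd(dppf)Cl2 (5 mol%), K3PO4, dioxane/H2O, 70 °C
Reagents that add atoms: vinylboronic acid pinacol ester (C=CB1OC(C)(C)C(C)(C)O1)
Why: Suzuki–Miyaura coupling should be easy because the β-bromo enal is a vinylogous acyl bromide that adds readily to zerovalent palladium, so the vinyl group (C6–C7) is installed at C5 with the tetrasubstituted alkene retained.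

Step 5
Reactants: 7 methyl (S)-3-formyl-1-methyl-2-vinylcyclohex-2-ene-1-carboxylate
Product: 8 methyl (S)-3-(hydroxymethyl)-1-methyl-2-vinylcyclohex-2-ene-1-carboxylate
Conditions: NaBH4, CeCl3·7H2O, MeOH, −20 → 0 °C
Reagents that add atoms: none
Why: Luche reduction delivers hydride 1,2 to the aldehyde only and should leave the hindered methyl ester and the diene intact.

Step 6
Reactants: 8 methyl (S)-3-(hydroxymethyl)-1-methyl-2-vinylcyclohex-2-ene-1-carboxylate
Product: 9 methyl (S)-3-{[(tert-butyldimethylsilyl)oxy]methyl}-1-methyl-2-vinylcyclohex-2-ene-1-carboxylate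
Conditions: TBSCl, imidazole, DMF, rt
Reagents that add atoms: tert-butyldimethylsilyl chloride (CC(C)(C)[Si](C)(C)Cl)
Why: Standard silylation of a primary alcohol; a silyl ether is chosen over an acetal because it is a poor ligand for SnCl4, is less prone to ionise at the allylic position in step 10, does not steer the hydrogenation in step 12, and is removed by fluoride without touching aryl acetates.

Step 7
Reactants: 10 1,2,4-trimethoxybenzene
Product: 11 2-(2,3,6-trimethoxyphenyl)propan-2-ol
Conditions: n-BuLi, THF, 0 °C → rt; acetone, −78 °C → rt; H2O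
Reagents that add atoms: acetone (CC(C)=O)
Why: Directed ortho-metalation removes the C3 proton flanked by two methoxy groups and the aryllithium adds to acetone, which fixes the isopropyl carbon between the 2- and 4-oxygens, a pattern that O-monomethylation of 3-isopropylcatechol would not give because the less hindered oxygen reacts first.

Step 8
Reactants: 11 2-(2,3,6-trimethoxyphenyl)propan-2-ol
Product: 12 2-isopropyl-1,3,4-trimethoxybenzene
Conditions: Et3SiH, CF3CO2H, CH2Cl2, 0 °C → rt
Reagents that add atoms: none
Why: Ionic hydrogenation should proceed because the tertiary benzylic cation formed in CF3CO2H is captured by silane hydride.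

Step 9
Reactants: 12 2-isopropyl-1,3,4-trimethoxybenzene
Product: 13 2-methoxy-3-isopropyl-1,4-benzoquinone
Conditions: (NH4)2Ce(NO3)6, MeCN/H2O, 0 °C
Reagents that add atoms: water (O)
Why: Oxidative demethylation by tetravalent cerium converts the para-dimethoxy pair into the para-quinone and keeps the remaining methoxy group next to the isopropyl group.

Step 10
Reactants: 9 methyl (S)-3-{[(tert-butyldimethylsilyl)oxy]methyl}-1-methyl-2-vinylcyclohex-2-ene-1-carboxylate; 13 2-methoxy-3-isopropyl-1,4-benzoquinone
Product: 15 methyl 20-[(tert-butyldimethylsilyl)oxy]-11,14-dihydroxy-12-methoxyabieta-5,8,11,13-tetraen-19-oate, via ene-dione cycloadduct 14 (not isolated)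
Conditions: 13, SnCl4 (1.2 equiv), CH2Cl2, −78 °C; then 9, −78 → −30 °C; aq. NaHCO3; then Et3N, degassed THF, 0 °C, Ar; aq. Na2S2O4 wash
Reagents that add atoms: none
Why: SnCl4 chelates the C11 carbonyl and the C12 methoxy oxygen of 13, so the C8=C9 bond is polarised with its largest LUMO coefficient at C8 (the C14 carbonyl is only a vinylogous ester), and diene 9 adds in a concerted but asynchronous [4+2] cycloaddition in which the unhindered, more nucleophilic terminus C7 bonds to C8 ahead of closure of tetrasubstituted C10 onto C9. The closest known reaction type is the Lewis acid-promoted Diels–Alder reaction of 1-vinylcyclohexenes with 2-methoxy-1,4-benzoquinones. Ring B (C5–C6–C7–C8–C9–C10) is closed by this suprafacial six-electron cycloaddition, which forms C7–C8 and C9–C10 in one operation, and Et3N then enolises the cis-fused ene-dione 14 twice, aromatising ring C and erasing the transient C8 and C9 centers (so endo or exo approach is immaterial). The only lasting new stereocenter is C10, and it is controlled by C4: in the reactive half-chair the ester (smaller A value than methyl) should sit pseudoaxial on the β face, so the quinone approaches the α face anti to C19 and the CH2OTBS group ends up β, cis to the ester. The step needs regioselectivity, which the methoxy group and the tin chelate secure, and facial selectivity, which rests only on this modest conformational bias, so any C10 epimer is removed at step 13, where it cannot lactonise. The inside (cis) CH2OTBS group on C10 slows the reaction, which is why stoichiometric activation at low temperature is used.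

Step 11
Reactants: 15 methyl 20-[(tert-butyldimethylsilyl)oxy]-11,14-dihydroxy-12-methoxyabieta-5,8,11,13-tetraen-19-oate
Product: 16 methyl 11,14-diacetoxy-20-[(tert-butyldimethylsilyl)oxy]-12-methoxyabieta-5,8,11,13-tetraen-19-oate
Conditions: Ac2O, pyridine, DMAP (cat.), CH2Cl2, rt, Ar
Reagents that add atoms: acetic anhydride (CC(=O)OC(C)=O)
Why: DMAP-catalysed acylation caps both hindered phenols of the crude hydroquinone, which stops air oxidation to the quinone and deactivates ring C toward the later chromium oxidation.

Step 12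
Reactants: 16 methyl 11,14-diacetoxy-20-[(tert-butyldimethylsilyl)oxy]-12-methoxyabieta-5,8,11,13-tetraen-19-oate
Product: 17 methyl 11,14-diacetoxy-20-[(tert-butyldimethylsilyl)oxy]-12-methoxy-5α-abieta-8,11,13-trien-19-oate
Conditions: H2 (50 bar), Pd/C, EtOAc, 40 °C
Reagents that add atoms: none
Why: Heterogeneous hydrogenation should deliver hydrogen to the α face, because the β face of C5=C6 is covered by the axial C19 ester on C4 and the axial CH2OTBS group on C10, which sets 5α-H (trans A/B fusion) as in the hydrogenation of Δ5-steroids.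

Step 13
Reactants: 17 methyl 11,14-diacetoxy-20-[(tert-butyldimethylsilyl)oxy]-12-methoxy-5α-abieta-8,11,13-trien-19-oate
Product: 19 11,14-diacetoxy-12-methoxy-5α-abieta-8,11,13-trien-19,20-olide, via hydroxy ester 18 (not isolated)
Conditions: HF·pyridine, THF, 0 °C → rt; then TsOH·H2O (cat.), toluene, 80 °C
Reagents that add atoms: none
Why: Fluoride-mediated desilylation spares the aryl acetates, and the freed 10β-CH2OH lies 1,3-diaxial to the 4β-ester, so acid-catalysed lactonisation with loss of methanol closes the δ-lactone, which only the C10 epimer with cis C19/C20 can form.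

Step 14
Reactants: 19 11,14-diacetoxy-12-methoxy-5α-abieta-8,11,13-trien-19,20-olide
Product: 20 11,14-diacetoxy-12-methoxy-7-oxo-5α-abieta-8,11,13-trien-19,20-olide
Conditions: CrO3, AcOH, 15 °C → rt
Reagents that add atoms: chromium trioxide (O=[Cr](=O)=O)
Why: Benzylic oxidation by hexavalent chromium should select C7, the only benzylic methylene, because the isopropyl methine is held in the ring plane between OMe and OAc and the acetates protect ring C from oxidation to a quinone.

Step 15
Reactants: 20 11,14-diacetoxy-12-methoxy-7-oxo-5α-abieta-8,11,13-trien-19,20-olide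
Product: 21 11,14-dihydroxy-12-methoxy-7-oxo-5α-abieta-8,11,13-trien-19,20-olide (target)
Conditions: HCl (1.25 M in MeOH, degassed), 45 °C, Ar
Reagents that add atoms: none
Why: Acid-catalysed transesterification removes both aryl acetates under oxygen-free, non-basic conditions that avoid oxidation of the hydroquinone, while the lactone persists as the thermodynamic sink of the 1,3-diaxial C19/C20 pair and no stereocenter is enolisable (C5 is β to the ketone).

**Compound list**

1 | methyl 2-oxocyclohexane-1-carboxylate | COC(=O)C1CCCCC1=O | starting material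
2 | D-valine tert-butyl ester, tert-butyl (2R)-2-amino-3-methylbutanoate | CC(C)[C@@H](N)C(=O)OC(C)(C)C | starting material
3 | methyl 2-{[(2R)-1-tert-butoxy-3-methyl-1-oxobutan-2-yl]amino}cyclohex-1-ene-1-carboxylate | COC(=O)C1=C(N[C@H](C(C)C)C(=O)OC(C)(C)C)CCCC1 | intermediate
4 | alkylated imine, methyl (1S)-1-methyl-2-{[(2R)-1-tert-butoxy-3-methyl-1-oxobutan-2-yl]imino}cyclohexane-1-carboxylate | CC(C)[C@@H](N=C1CCCC[C@]1(C)C(=O)OC)C(=O)OC(C)(C)C | intermediate
5 | methyl (S)-1-methyl-2-oxocyclohexane-1-carboxylate | O=C1CCCC[C@]1(C)C(=O)OC | intermediate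
6 | methyl (R)-2-bromo-3-formyl-1-methylcyclohex-2-ene-1-carboxylate | BrC1=C(C=O)CCC[C@]1(C)C(=O)OC | intermediate
7 | methyl (S)-3-formyl-1-methyl-2-vinylcyclohex-2-ene-1-carboxylate | C=CC1=C(C=O)CCC[C@]1(C)C(=O)OC | intermediate
8 | methyl (S)-3-(hydroxymethyl)-1-methyl-2-vinylcyclohex-2-ene-1-carboxylate | C=CC1=C(CO)CCC[C@]1(C)C(=O)OC | intermediate
9 | methyl (S)-3-{[(tert-butyldimethylsilyl)oxy]methyl}-1-methyl-2-vinylcyclohex-2-ene-1-carboxylate (ring A diene) | C=CC1=C(CO[Si](C)(C)C(C)(C)C)CCC[C@]1(C)C(=O)OC | intermediate
10 | 1,2,4-trimethoxybenzene | COc1ccc(OC)c(OC)c1 | starting material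
11 | 2-(2,3,6-trimethoxyphenyl)propan-2-ol | COc1ccc(OC)c(C(C)(C)O)c1OC | intermediate
12 | 2-isopropyl-1,3,4-trimethoxybenzene | COc1ccc(OC)c(C(C)C)c1OC | intermediate
13 | 2-methoxy-3-isopropyl-1,4-benzoquinone | COC1=C(C(C)C)C(=O)C=CC1=O | intermediate
14 | ene-dione cycloadduct, methyl 20-[(tert-butyldimethylsilyl)oxy]-12-methoxy-11,14-dioxoabieta-5,12-dien-19-oate (8β-H, 9β-H, 10β-CH2OTBS, 4β-CO2Me, 4α-Me) | COC1=C(C(C)C)C(=O)[C@@H]2CC=C3[C@]([C@@H]2C1=O)(CO[Si](C)(C)C(C)(C)C)CCC[C@]3(C)C(=O)OC | intermediate
15 | methyl 20-[(tert-butyldimethylsilyl)oxy]-11,14-dihydroxy-12-methoxyabieta-5,8,11,13-tetraen-19-oate (4α-Me, 4β-CO2Me, 10β-CH2OTBS) | COc1c(O)c2c(c(O)c1C(C)C)CC=C1[C@]2(CO[Si](C)(C)C(C)(C)C)CCC[C@]1(C)C(=O)OC | intermediate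
16 | methyl 11,14-diacetoxy-20-[(tert-butyldimethylsilyl)oxy]-12-methoxyabieta-5,8,11,13-tetraen-19-oate | COc1c(OC(C)=O)c2c(c(OC(C)=O)c1C(C)C)CC=C1[C@]2(CO[Si](C)(C)C(C)(C)C)CCC[C@]1(C)C(=O)OC | intermediate
17 | methyl 11,14-diacetoxy-20-[(tert-butyldimethylsilyl)oxy]-12-methoxy-5α-abieta-8,11,13-trien-19-oate (trans A/B) | COc1c(OC(C)=O)c2c(c(OC(C)=O)c1C(C)C)CC[C@@H]1[C@]2(CO[Si](C)(C)C(C)(C)C)CCC[C@]1(C)C(=O)OC | intermediate
18 | hydroxy ester, methyl 11,14-diacetoxy-20-hydroxy-12-methoxy-5α-abieta-8,11,13-trien-19-oate | COc1c(OC(C)=O)c2c(c(OC(C)=O)c1C(C)C)CC[C@@H]1[C@]2(CO)CCC[C@]1(C)C(=O)OC | intermediate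
19 | 11,14-diacetoxy-12-methoxy-5α-abieta-8,11,13-trien-19,20-olide | COc1c(OC(C)=O)c2c(c(OC(C)=O)c1C(C)C)CC[C@@H]1[C@]23CCC[C@]1(C)C(=O)OC3 | intermediate
20 | 11,14-diacetoxy-12-methoxy-7-oxo-5α-abieta-8,11,13-trien-19,20-olide | COc1c(OC(C)=O)c2c(c(OC(C)=O)c1C(C)C)C(=O)C[C@@H]1[C@]23CCC[C@]1(C)C(=O)OC3 | intermediate
21 | 11,14-dihydroxy-12-methoxy-7-oxo-5α-abieta-8,11,13-trien-19,20-olide (4α-Me, 4β-C19 carbonyl, 5α-H, 10β-C20) | COc1c(O)c2c(c(O)c1C(C)C)C(=O)C[C@@H]1[C@]23CCC[C@]1(C)C(=O)OC3 | target

**Step count and risk**

Total steps: 15. Longest linear sequence: 12 (steps 1–6, then 10–15); the quinone branch (steps 7–9) is 3 steps.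

Steps most likely to fail:

1. Step 10 (key cycloaddition). What may go wrong: bond formation at the tetrasubstituted terminus with its inside CH2OTBS group is slow, so Lewis-acid-induced ionisation of the allylic silyl ether, cationic oligomerisation of the electron-rich diene, or incomplete facial selectivity at C10 can erode the outcome. Fallback: it sets out from 9 and 13 and returns at 16. The two are combined without Lewis acid under 12 kbar in CH2Cl2 at room temperature (pressure-promoted neutral cycloaddition) to give adduct 14, which is enolised with Et3N and oxidised in the same flask with Ag2O to the air-stable tricyclic quinone methyl 20-[(tert-butyldimethylsilyl)oxy]-12-methoxy-11,14-dioxoabieta-5,8,12-trien-19-oate F1. This quinone can be chromatographed and freed from any C10 epimer, and reductive acetylation (zinc dust, Ac2O, Et3N) then gives diacetate 16.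

2. Step 12 (hydrogenation). What may go wrong: hydrogen uptake stalls because the trisubstituted C5=C6 bond lies between two quaternary carbons, or partial loss of the silyl group lets a free CH2OH steer hydrogen to the β face. Fallback: it sets out from 16 and returns at 17. The alkene is reduced by metal hydride hydrogen atom transfer (Mn(dpm)3 with trivalent manganese as catalyst, PhSiH3, t-BuOOH, i-PrOH, rt): the hydrogen atom adds to C6 and the tertiary C5 radical is quenched from the open α face, away from the two axial β groups. This fallback makes no new compound (F0).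

3. Step 14 (benzylic oxidation). What may go wrong: oxidation at C7 is slowed by the peri acetate at C14, so attack at the isopropyl methine or oxidative degradation of ring C competes. Fallback: it sets out from 16 and returns at 20. C7 is oxidised while it is both benzylic and allylic (CrO3, 3,5-dimethylpyrazole, CH2Cl2, −20 °C) to the enone methyl 11,14-diacetoxy-20-[(tert-butyldimethylsilyl)oxy]-12-methoxy-7-oxoabieta-5,8,11,13-tetraen-19-oate F2. Hydrogenation of the conjugated C5=C6 bond (H2, Pd/C, EtOAc) from the α face gives methyl 11,14-diacetoxy-20-[(tert-butyldimethylsilyl)oxy]-12-methoxy-7-oxo-5α-abieta-8,11,13-trien-19-oate F3. HF·pyridine then TsOH·H2O in toluene removes the silyl group and closes the lactone through methyl 11,14-diacetoxy-20-hydroxy-12-methoxy-7-oxo-5α-abieta-8,11,13-trien-19-oate F4 to give 20.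

**Further compounds**

F1 | step 10 | methyl 20-[(tert-butyldimethylsilyl)oxy]-12-methoxy-11,14-dioxoabieta-5,8,12-trien-19-oate | COC1=C(C(C)C)C(=O)C2=C(C1=O)[C@@]3(CO[Si](C)(C)C(C)(C)C)CCC[C@](C)(C(=O)OC)C3=CC2
F0 | step 12 | none | none
F2 | step 14 | methyl 11,14-diacetoxy-20-[(tert-butyldimethylsilyl)oxy]-12-methoxy-7-oxoabieta-5,8,11,13-tetraen-19-oate | COc1c(OC(C)=O)c2c(c(OC(C)=O)c1C(C)C)C(=O)C=C1[C@]2(CO[Si](C)(C)C(C)(C)C)CCC[C@]1(C)C(=O)OC
F3 | step 14 | methyl 11,14-diacetoxy-20-[(tert-butyldimethylsilyl)oxy]-12-methoxy-7-oxo-5α-abieta-8,11,13-trien-19-oate | COc1c(OC(C)=O)c2c(c(OC(C)=O)c1C(C)C)C(=O)C[C@@H]1[C@]2(CO[Si](C)(C)C(C)(C)C)CCC[C@]1(C)C(=O)OC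
F4 | step 14 | methyl 11,14-diacetoxy-20-hydroxy-12-methoxy-7-oxo-5α-abieta-8,11,13-trien-19-oate | COc1c(OC(C)=O)c2c(c(OC(C)=O)c1C(C)C)C(=O)C[C@@H]1[C@]2(CO)CCC[C@]1(C)C(=O)OC
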